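(The runs are calculated on assumed constants, noise included.)

A target molecule is what we follow: it forms early, and after that it stands a small chance of leaving each day.

- theta: substrate 0.075 M; target 3 mM; run made earlier
- flask: substrate 0.075 M; target 1.50 mM; time 15 d

- theta (time / d: target / %, substrate / %): 0.333: 99.7, 0.3; 0.833: 98.1, 0.1; 2.08: 92.8, 0.5; 5.00: 81.4, 0.2

(each reading ± 0.5 percentage points)



1. time up to 15 d at which target stands highest
2. the amount of target, in percent of the substrate charged, at that time
3. earliest time at which at least nineteen twentieths of that best amount are there, in d
4. latest time at which they still are, in d

**Fast rung.** The first reading of the theta run, at 0.333 d, shows 0.3% substrate and 99.7% target. This reading gives a bound on the conversion in the theta run and not a rate. The flask carries half the target charge of the theta run, so we expect the same rung a little later and watch the first half day closely.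

**Slow rung.** From 0.833 d to 5.00 d, target in the theta run falls from 98.1% to 81.4%. This gives 0.0448 /d, a reading with its scatter: the fade rate, the chance per day that a target molecule leaves. Its half-life of 15.5 d is far longer than the fast rung, so we put the peak in the flask at the end of that rung. By our reckoning, the window down to the asked share of the best closes 1.15 d after the peak.

**The forecast.** It reads the flask thus: “target seeds its own formation, then slowly decays”. It gives 100% at 0.2 d, opening at 0.13 d and shutting at 1.4 d. Its width after the peak, 1.20 d, is slightly more than ours.

**The result.** The flask peaks at 97.7% at 0.247 d, opens at 0.150 d and shuts at 1.61 d. Its width of 1.36 d is more than our 1.15 d.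

    substrate ⇌ dormant form (K = 0.990, k = 5.00 × 10⁻⁶ /s)
    substrate → target (k = 1.70 × 10⁻⁷ /s)
    target ⇌ isomer of the product (K = 92.0, k = 5.80 × 10⁻⁷ /s)
    substrate + target → 2 target (k = 0.00690 /M/s)

In the flask at 0.0885 d, the half-life of substrate is 0.72 h by the seeded step, known as autocatalysis, against 1.6 d by the forward step alone into the dormant form. The dormant form in the flask stands at 3.45% at 0.247 d and 2.01% at 1.50 d. Carried to the neighbour flask left until 6.0 d, the fade rate takes the peak of 97.7% down to 75.5%, and that flask holds 75.9%.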